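| flask | starting material | coupling partner | remark | time |
|---|---|---|---|---|
| summer | 0.20 M | 0.80 equiv (fed, over 80 min) | the very flask that is asked about, followed so far |  |
| midnight | 0.13 M | 0.80 equiv (fed, over 80 min) | run made earlier |  |
| flask | 0.20 M | 0.800 equiv (fed, over 80 min) |  | 5.0 d |

- summer (time / d: isomer of the product / %, target / %, starting material / %): 0.0278: 2.5, 2.5, 82.4; 0.0556: 9.1, 9.8, 70.5; 0.125: 11.7, 24.4, 54.6; 0.250: 8.4, 39.6, 43.6; 0.500: 3.3, 57.6, 32.3; 1.25: 0.3, 74.5, 19.9; 2.50: 0.1, 79.9, 16.8
- midnight (time / d: isomer of the product / %, target / %, starting material / %): 0.0556: 6.7, 7.2, 73.9; 0.104: 9.9, 15.7, 63.0; 0.250: 7.3, 34.2, 49.6; 0.500: 3.5, 51.5, 38.2; 1.04: 1.1, 67.0, 25.9; 2.50: 0.2, 77.4, 18.6; 5.00: 0.3, 79.9, 16.8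

(readings scatter by 0.3 percentage points)

- steps thought possible: starting material <-> tautomer; starting material + coupling partner <-> isomer of the product; coupling partner + tautomer -> target

* time up to 5.0 d at which isomer of the product stands highest
* the amount of isomer of the product, in percent of the starting material charged, at that time

**The rise.** During the first 80 min the coupling partner enters the summer flask, which is the flask asked about, and the isomer of the product climbs to 9.1% by 0.0556 d, a mean slope of 1.64 d⁻¹ as a share of the charge.

**The balance.** Coupling partner is the limiting reagent, and each isomer or target holds one partner. Once the feed has ended, free partner is therefore the charge less both, in percent of the starting material charged: 61.1% at 0.0556 d and 43.9% at 0.125 d in the summer run, and 54.4% at 0.104 d in the midnight run.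

**The top.** Isomer belongs to one reversible step, so at its top it forms as fast as it reverts. There [isomer]/([starting material][free partner]) is the equilibrium value, here called the holding constant. The highest reading of each run, taken near its top and with its scatter, gives 2.44 M⁻¹ for summer and 2.22 M⁻¹ for midnight, and their mean is the value read for the holding constant 2.33 M⁻¹.

**The crossing.** At 0.0556 d the summer ratio is 1.06 M⁻¹. Interpolating to the holding constant, this reckoning puts the top near 0.120 d, about the height of 11.7%. Afterwards, in the summer run, target takes nearly all of the partner, and isomer reads 0.1% at 2.50 d.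

**The forecast.** It gives 0.12 d (0.095 d to 0.145 d) and 11.8% (11.4% to 12.4%): “The peak falls near 0.12 d, barely above the 11.7% measured at 0.125 d”.

**The result.** The flask tops at 12.4% at 0.107 d, within the forecast's tolerance.

    starting material ⇌ tautomer (K = 0.220, k = 0.460 h⁻¹)
    starting material + coupling partner ⇌ isomer of the product (K = 2.30 M⁻¹, k = 1.70 M⁻¹ h⁻¹)
    coupling partner + tautomer → target (k = 8.60 M⁻¹ h⁻¹)

**The limit.** At that top the flask holds 57.4% starting material and 58.5% of its own partner charge, and the holding constant turns these into 12.5% isomer. A neighbour flask with 0.34 M of starting material tops at 16.5%, higher than the forecast's upper end of 12.4% for this flask. At that top the holding constant asks a product of the free shares of starting material and partner of 0.208, against 0.265 in this flask.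

All runs stem from a simulated flask on assumed constants, and the scatter is random.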